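**Retrosynthetic overview**

1. Numbering: ring A is C1(=O)–C2=C3(Me)–C4–C10(Me)–C11; C5 bridges C4 and C11 (cyclobutane C4–C5–C11–C10); ring C is C5–C6(Me2)–C7–C8–C9–C10. The strategy rests on the fact that the methyl-bearing quaternary C10 is β to the C1 ketone through C11 and that C11 is also bonded to C5, so methyl addition at C10 of a C10=C11 enone produces the enolate that closes the cyclobutane.
2. Target ⇒ C7 senecioate by acylation; C9 isovalerate and anti C7–OH by Evans–Tishchenko reduction; C9–O by catalyst-controlled conjugate borylation of a C8=C9 enone; ring C by aldol condensation (C8–C9) of a C7 methyl ketone (Wacker of the C6 vinyl group) with a C9 aldehyde (Tamao–Fleming oxidation of the C10 silylmethyl arm).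
3. Ring A enone C2=C3(Me) ⇒ bicyclo[3.1.1]heptan-2-one 14 by dehydrogenation, methyl cuprate addition, bromination and anti elimination.
4. 14 ⇒ monocyclic enone mesylate 11: C10–CH3 and C5–C11 are made in one flask by conjugate methylation and 4-exo-tet enolate alkylation with inversion at C5.
5. 11 ⇒ 3-ethoxycyclohexenone 1, aldehyde 4 and silylmethyl Grignard reagent 8 (syn Mukaiyama aldol for C4/C5, Stork–Danheiser transposition). Ring order: ring A (from 1), cyclobutane (step 7), ring C (step 14).

Key step: step 7

Remark: 2,2-dimethylbut-3-enal (4) is taken as commercially available and is used freshly distilled; atom numbers C1–C11 in names follow the target numbering given in the overview.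

**Step 1**
Reactants: 1 3-ethoxycyclohex-2-en-1-one
Product: 3 1-ethoxy-3-(trimethylsilyloxy)cyclohexa-1,3-diene, via lithium dienolate 2 (not isolated)
Conditions: LDA, THF, −78 °C; Me3SiCl, −78 → 0 °C
Reagents that add atoms: chlorotrimethylsilane, C[Si](C)(C)Cl
Why: Kinetic deprotonation of the vinylogous ester occurs at the α′ carbon (C6 of 1), and O-silylation of the cross-conjugated dienolate should give the 2-silyloxy diene; no stereocentre is formed.

**Step 2**
Reactants: 3 1-ethoxy-3-(trimethylsilyloxy)cyclohexa-1,3-diene; 4 2,2-dimethylbut-3-enal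
Product: 6 (6S)-3-ethoxy-6-[(1S)-1-hydroxy-2,2-dimethylbut-3-en-1-yl]cyclohex-2-en-1-one, via silyl ether 5 (not isolated)
Conditions: chiral (acyloxy)borane from (2S,3S)-2-O-(2,6-diisopropoxybenzoyl)tartaric acid and BH3·THF (20 mol %), EtCN, −78 °C; then 0.5 M HCl, THF, 0 °C
Reagents that add atoms: none
Why: Catalytic asymmetric Mukaiyama aldol through an open transition state, in which the terminal carbon of the silyl enol ether attacks the Si face of the boron-bound aldehyde and the syn adduct forms irrespective of enol ether geometry, which sets C5 (S) and C4 (6S in this name); the tartrate antipode named is the one expected to give Si-face attack, to be confirmed by Mosher ester analysis of 6.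

**Step 3**
Reactants: 6 (6S)-3-ethoxy-6-[(1S)-1-hydroxy-2,2-dimethylbut-3-en-1-yl]cyclohex-2-en-1-one
Product: 5 (6S)-3-ethoxy-6-[(1S)-2,2-dimethyl-1-(trimethylsilyloxy)but-3-en-1-yl]cyclohex-2-en-1-one
Conditions: Me3SiCl, imidazole, CH2Cl2, 0 °C
Reagents that add atoms: chlorotrimethylsilane, C[Si](C)(C)Cl
Why: Silylation of the purified aldol under weak base masks the hydroxyl so that the organometallic reagent of step 5 cannot form an aldolate and cause retro-aldol cleavage; imidazole should not epimerise C4.

**Step 4**
Reactants: 7 (chloromethyl)dimethylphenylsilane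
Product: 8 [(dimethylphenylsilyl)methyl]magnesium chloride
Conditions: Mg, BrCH2CH2Br (cat.), THF, reflux
Reagents that add atoms: magnesium, [Mg]
Why: Grignard formation by insertion of magnesium into the C–Cl bond, which is routine for α-silyl alkyl chlorides.

**Step 5**
Reactants: 5 (6S)-3-ethoxy-6-[(1S)-2,2-dimethyl-1-(trimethylsilyloxy)but-3-en-1-yl]cyclohex-2-en-1-one; 8 [(dimethylphenylsilyl)methyl]magnesium chloride
Product: 10 (4R)-3-[(dimethylphenylsilyl)methyl]-4-[(1S)-1-hydroxy-2,2-dimethylbut-3-en-1-yl]cyclohex-2-en-1-one, via tertiary alkoxide 9 (not isolated)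
Conditions: CeCl3, THF, −78 → 0 °C; then 1 M HCl, THF, 0 °C → rt
Reagents that add atoms: water, O
Why: Stork–Danheiser transposition, in which the cerium-modified Grignard reagent adds 1,2 to the vinylogous ester carbonyl without enolising C4 and dilute acid then hydrolyses the enol ether, eliminates the tertiary hydroxyl and cleaves the O–SiMe3 group, giving the C10=C11 enone with the silylmethyl arm on C10; the carbinol centre of 9 is lost again and C4 and C5 are untouched.

**Step 6**
Reactants: 10 (4R)-3-[(dimethylphenylsilyl)methyl]-4-[(1S)-1-hydroxy-2,2-dimethylbut-3-en-1-yl]cyclohex-2-en-1-one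
Product: 11 (1S)-1-[(1R)-2-[(dimethylphenylsilyl)methyl]-4-oxocyclohex-2-en-1-yl]-2,2-dimethylbut-3-en-1-yl methanesulfonate
Conditions: MsCl, Et3N, CH2Cl2, −20 → 0 °C
Reagents that add atoms: methanesulfonyl chloride, CS(=O)(=O)Cl
Why: Mesylation through sulfene tolerates the neopentyl-type secondary alcohol, and because the C5–O bond is not broken C5 keeps its configuration.

**Step 7**
Reactants: 11 (1S)-1-[(1R)-2-[(dimethylphenylsilyl)methyl]-4-oxocyclohex-2-en-1-yl]-2,2-dimethylbut-3-en-1-yl methanesulfonate
Product: 14 (1R,5S,6R,7S)-6-[(dimethylphenylsilyl)methyl]-6-methyl-7-(2-methylbut-3-en-2-yl)bicyclo[3.1.1]heptan-2-one, via silyl enol ether 12 (not isolated), via lithium enolate 13 (not isolated)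
Conditions: Me2CuLi (from CuI, 2 MeLi), Me3SiCl, THF, −78 → −40 °C; volatiles removed, pentane, filtered from copper salts under Ar; MeLi (1.0 equiv), THF, 0 °C; DMPU, 0.01 M, 0 → 45 °C
Reagents that add atoms: lithium dimethylcuprate, [Li+].C[Cu-]C
Why: Me3SiCl-accelerated conjugate addition of Me2CuLi to the β,β-disubstituted enone gives the C1=C11 silyl enol ether 12 as a single regioisomer, MeLi cleaves the O–Si bond to the lithium enolate 13, and C11 of 13 displaces the C5 mesylate. The closest known chemistry is the tandem cuprate conjugate addition–intramolecular enolate alkylation and the closure of bicyclo[3.1.1]heptanones by attack of a cyclohexanone enolate on a sulfonate carried by the C4 substituent. The cyclobutane (C4–C5–C11–C10) closes in the 4-exo-tet mode with the C4–C5 bond axial, and O-alkylation is excluded because it would give a bridgehead enol ether. C10 is set by addition anti to the C4 branch, which allylic (1,2) strain against the silylmethyl group holds pseudoaxial; C11 follows from the cis 1,3-bridge that C5 must make; C5 is set by inversion of the (S)-mesylate, which places H toward the keto bridge and C6 on the side of the C9 arm. The step needs the C11 and not the C2 enolate, and substitution must outrun proton transfer: the conjugate addition fixes the enolate regiochemistry, and aprotic conditions, one equivalent of MeLi, high dilution and DMPU are meant to preserve it while the neopentyl-type centre reacts.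

**Step 8**
Reactants: 14 (1R,5S,6R,7S)-6-[(dimethylphenylsilyl)methyl]-6-methyl-7-(2-methylbut-3-en-2-yl)bicyclo[3.1.1]heptan-2-one
Product: 16 C2=C3 enone of 14 (bicyclo[3.1.1]hept-3-en-2-one; C4 C5 C10 C11 as in 14), via lithium enolate 15 (not isolated)
Conditions: LDA, THF, −78 °C; N-tert-butylbenzenesulfinimidoyl chloride, −78 °C
Reagents that add atoms: none
Why: Deprotonation can only occur at C2 because C11 is a cyclobutane bridgehead, and the enolate is dehydrogenated in one flask by attack on sulfur from the open face and syn elimination of the sulfenamide with a C3–H on that face; no stereocentre is touched.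

**Step 9**
Reactants: 16 C2=C3 enone of 14
Product: 17 trimethylsilyl enol ether (C1=C2) of the C3-methyl ketone, methyl on the face of the C5 bridge
Conditions: Me2CuLi (from CuI, 2 MeLi), Me3SiCl, THF, −78 °C
Reagents that add atoms: lithium dimethylcuprate, [Li+].C[Cu-]C; chlorotrimethylsilane, C[Si](C)(C)Cl
Why: Conjugate addition of the cuprate to C3 from the face of the C5–H bridge, away from the C10 methyl group, with in situ O-silylation; the new C3 centre is temporary.

**Step 10**
Reactants: 17 trimethylsilyl enol ether of the C3-methyl ketone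
Product: 19 C3-methyl C2=C3 enone (3-methyl enone of ring A; C4 C5 C10 C11 as in 14), via bromo ketone 18 (not isolated)
Conditions: NBS, THF, 0 °C; then LiBr, Li2CO3, DMF, 110 °C
Reagents that add atoms: none
Why: Electrophilic bromination of the silyl enol ether places bromine on C2 anti to the C10 methyl bridge and therefore trans to the C3–H, so base-mediated anti elimination of HBr should give the enone carrying the C3 methyl group, whereas a syn elimination (palladium enolate or selenoxide) would need the face of C2 that the C10 methyl group covers; the C3 stereocentre disappears.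

**Step 11**
Reactants: 19 C3-methyl C2=C3 enone
Product: 20 C7 methyl ketone of 19 (3-methylbutan-2-on-3-yl group on C5)
Conditions: PdCl2 (10 mol %), CuCl (1 equiv), O2 (1 atm), DMF/H2O 7:1, rt
Reagents that add atoms: water, O
Why: Tsuji–Wacker oxidation by Markovnikov hydroxypalladation of the monosubstituted C7=C8 alkene gives the methyl ketone, while the electron-poor trisubstituted enone alkene should not react.

**Step 12**
Reactants: 20 C7 methyl ketone
Product: 22 C9 primary alcohol (hydroxymethyl on C10), via acetoxysilane 21 (not isolated)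
Conditions: Hg(OAc)2, AcOOH (32% in AcOH), AcOH, rt
Reagents that add atoms: peracetic acid, CC(=O)OO
Why: Tamao–Fleming oxidation, in which ipso-mercuridesilylation removes the phenyl group and peracid inserts oxygen into the C9–Si bond with migration of carbon to oxygen; the medium is only weakly acidic, so the enone, the methyl ketone and the cyclobutane should survive.

**Step 13**
Reactants: 22 C9 primary alcohol
Product: 23 C9 aldehyde (formyl on C10)
Conditions: Dess–Martin periodinane, CH2Cl2, rt
Reagents that add atoms: none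
Why: Dess–Martin oxidation of the neopentyl primary alcohol gives an aldehyde that has no α-hydrogen and so cannot epimerise or enolise.

**Step 14**
Reactants: 23 C9 aldehyde
Product: 25 tricyclic C8=C9 enone (ring C cyclohept-2-enone with C7=O; ring A enone retained), via aldol 24 (not isolated)
Conditions: KOH, MeOH, 0 → 40 °C
Reagents that add atoms: none
Why: Intramolecular aldol condensation (7-enolendo-exo-trig) in which the C8 methyl is the only enolisable position that can reach the non-enolisable C9 aldehyde, and E1cB loss of water from both C9 epimers of 24 converges on the C8=C9 enone.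

**Step 15**
Reactants: 25 tricyclic C8=C9 enone
Product: 27 (9R) β-hydroxy ketone (C9–OH on the side of C11; C7=O), via boryl ketone 26 (not isolated)
Conditions: CuCl (5 mol %), NaOt-Bu (10 mol %), (R)-1-[(S)-2-(diphenylphosphino)ferrocenyl]ethyldicyclohexylphosphine or its antipode (6 mol %), B2pin2, MeOH, THF, rt; then NaBO3·4H2O, THF/H2O, rt
Reagents that add atoms: sodium perborate, [Na+].[O-]OB=O
Why: Copper-catalysed enantioselective conjugate borylation of the β-monosubstituted cycloheptenone (the β,β-disubstituted ring A enone is much less reactive), in which the ligand antipode that delivers boron to the C9 face syn to C11 is chosen because the substrate itself barely distinguishes the two faces, followed by perborate oxidation of the C–B bond with retention.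

**Step 16**
Reactants: 27 (9R) β-hydroxy ketone
Product: 28 (7R,9R) C7 alcohol C9 isovalerate (C7–OH trans to the C9 ester)
Conditions: SmI2 (30 mol %), 3-methylbutanal (8 equiv), THF, −10 °C
Reagents that add atoms: 3-methylbutanal, CC(C)CC=O
Why: Evans–Tishchenko reaction, in which the C9 hydroxyl forms a hemiacetal with the aldehyde and samarium-templated intramolecular hydride transfer to C7 from the side of the C9 oxygen sets the C7 hydroxyl anti (trans) to C9–O while turning the C9 oxygen into the isovalerate; only a β-hydroxy ketone can react, so the ring A enone is left alone.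

**Step 17**
Reactants: 28 (7R,9R) C7 alcohol C9 isovalerate
Product: 29 target CNP0214473.1 (C7 3-methylbut-2-enoate and C9 3-methylbutanoate)
Conditions: 3-methylbut-2-enoyl chloride, pyridine, DMAP (cat.), CH2Cl2, 0 °C → rt
Reagents that add atoms: 3-methylbut-2-enoyl chloride, CC(C)=CC(Cl)=O
Why: DMAP-catalysed acylation of the hindered C7 alcohol, with pyridine in place of a trialkylamine to limit vinylketene formation and deconjugation of the senecioyl group; the trans relation of C7–OH and the C9 ester disfavours acyl migration and no stereocentre changes.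

**Compound list**

1 | 3-ethoxycyclohex-2-en-1-one | CCOC1=CC(=O)CCC1 | starting material
2 | lithium 5-ethoxycyclohexa-1,5-dien-1-olate (kinetic dienolate of 1) | CCOC1=CC(O[Li])=CCC1 | intermediate
3 | 1-ethoxy-3-(trimethylsilyloxy)cyclohexa-1,3-diene | CCOC1=CC(O[Si](C)(C)C)=CCC1 | intermediate
4 | 2,2-dimethylbut-3-enal | CC(C)(C=C)C=O | starting material
5 | (6S)-3-ethoxy-6-[(1S)-2,2-dimethyl-1-(trimethylsilyloxy)but-3-en-1-yl]cyclohex-2-en-1-one | O=C2C=C(OCC)CC[C@H]2[C@H](O[Si](C)(C)C)C(C)(C)C=C | intermediate
6 | (6S)-3-ethoxy-6-[(1S)-1-hydroxy-2,2-dimethylbut-3-en-1-yl]cyclohex-2-en-1-one (syn aldol) | O=C2C=C(OCC)CC[C@H]2[C@H](O)C(C)(C)C=C | intermediate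
7 | (chloromethyl)dimethylphenylsilane | C[Si](C)(CCl)c1ccccc1 | starting material
8 | [(dimethylphenylsilyl)methyl]magnesium chloride | C[Si](C)(C[Mg]Cl)c1ccccc1 | intermediate
9 | (6S)-1-[(dimethylphenylsilyl)methyl]-3-ethoxy-6-[(1S)-2,2-dimethyl-1-(trimethylsilyloxy)but-3-en-1-yl]cyclohex-2-en-1-ol, C1 epimers, present as its alkoxide | OC2(C[Si](C)(C)c1ccccc1)C=C(OCC)CC[C@H]2[C@H](O[Si](C)(C)C)C(C)(C)C=C | intermediate
10 | (4R)-3-[(dimethylphenylsilyl)methyl]-4-[(1S)-1-hydroxy-2,2-dimethylbut-3-en-1-yl]cyclohex-2-en-1-one | C[Si](C)(c1ccccc1)CC2=CC(=O)CC[C@H]2[C@H](O)C(C)(C)C=C | intermediate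
11 | (1S)-1-[(1R)-2-[(dimethylphenylsilyl)methyl]-4-oxocyclohex-2-en-1-yl]-2,2-dimethylbut-3-en-1-yl methanesulfonate | C[Si](C)(c1ccccc1)CC2=CC(=O)CC[C@H]2[C@H](OS(C)(=O)=O)C(C)(C)C=C | intermediate
12 | (1S)-1-[(1R,2R)-2-[(dimethylphenylsilyl)methyl]-2-methyl-4-(trimethylsilyloxy)cyclohex-3-en-1-yl]-2,2-dimethylbut-3-en-1-yl methanesulfonate (methyl trans to the C4 branch) | C[Si](C)(c1ccccc1)C[C@@]2(C)C=C(O[Si](C)(C)C)CC[C@H]2[C@H](OS(C)(=O)=O)C(C)(C)C=C | intermediate
13 | lithium enolate of 12 (O–Li in place of O–SiMe3, C1=C11 enolate) | C[Si](C)(c1ccccc1)C[C@@]2(C)C=C(O[Li])CC[C@H]2[C@H](OS(C)(=O)=O)C(C)(C)C=C | intermediate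
14 | (1R,5S,6R,7S)-6-[(dimethylphenylsilyl)methyl]-6-methyl-7-(2-methylbut-3-en-2-yl)bicyclo[3.1.1]heptan-2-one (C10 methyl and C5–H syn to the keto bridge) | C[Si](C)(c1ccccc1)C[C@@]2(C)[C@@H]3C(=O)CC[C@H]2[C@@H]3C(C)(C)C=C | intermediate
15 | lithium C1=C2 enolate of 14 | C[Si](C)(c1ccccc1)C[C@@]2(C)[C@@H]3C(O[Li])=CC[C@H]2[C@@H]3C(C)(C)C=C | intermediate
16 | C2=C3 enone of 14: 6-[(dimethylphenylsilyl)methyl]-6-methyl-7-(2-methylbut-3-en-2-yl)bicyclo[3.1.1]hept-3-en-2-one, C4 C5 C10 C11 as in 14 | C[Si](C)(c1ccccc1)C[C@@]2(C)[C@@H]3C(=O)C=C[C@H]2[C@@H]3C(C)(C)C=C | intermediate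
17 | 2-(trimethylsilyloxy)bicyclo[3.1.1]hept-2-ene with C3 methyl on the face of the C5 bridge, other centres as in 14 | C[Si](C)(c1ccccc1)C[C@@]2(C)[C@@H]3C(O[Si](C)(C)C)=C[C@@H](C)[C@H]2[C@@H]3C(C)(C)C=C | intermediate
18 | C2-bromo C3-methyl ketone, Br and CH3 both on the face of the C5 bridge | C[Si](C)(c1ccccc1)C[C@@]2(C)[C@@H]3C(=O)[C@@H](Br)[C@@H](C)[C@H]2[C@@H]3C(C)(C)C=C | intermediate
19 | 6-[(dimethylphenylsilyl)methyl]-4,6-dimethyl-7-(2-methylbut-3-en-2-yl)bicyclo[3.1.1]hept-3-en-2-one, C4 C5 C10 C11 as in 14 | C[Si](C)(c1ccccc1)C[C@@]2(C)[C@@H]3C(=O)C=C(C)[C@H]2[C@@H]3C(C)(C)C=C | intermediate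
20 | C7 methyl ketone: 7-(3-methyl-2-oxobutan-3-yl) analogue of 19 | C[Si](C)(c1ccccc1)C[C@@]2(C)[C@@H]3C(=O)C=C(C)[C@H]2[C@@H]3C(C)(C)C(C)=O | intermediate
21 | [(acetoxydimethylsilyl)methyl] analogue of 20 | CC(=O)O[Si](C)(C)C[C@@]2(C)[C@@H]3C(=O)C=C(C)[C@H]2[C@@H]3C(C)(C)C(C)=O | intermediate
22 | C9 alcohol: 6-(hydroxymethyl)-4,6-dimethyl-7-(3-methyl-2-oxobutan-3-yl)bicyclo[3.1.1]hept-3-en-2-one | OC[C@@]2(C)[C@@H]3C(=O)C=C(C)[C@H]2[C@@H]3C(C)(C)C(C)=O | intermediate
23 | C9 aldehyde: 6-formyl analogue of 22 | O=C[C@@]2(C)[C@@H]3C(=O)C=C(C)[C@H]2[C@@H]3C(C)(C)C(C)=O | intermediate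
24 | tricyclic aldol: C9–OH, C7=O, both C9 epimers | O=C1CC(O)[C@@]2(C)[C@@H]3C(=O)C=C(C)[C@H]2[C@@H]3C1(C)C | intermediate
25 | tricyclic bis-enone: C7=O with C8=C9, C1=O with C2=C3(Me) | O=C1C=C[C@@]2(C)[C@@H]3C(=O)C=C(C)[C@H]2[C@@H]3C1(C)C | intermediate
26 | C9 pinacolboryl C7 ketone, boron on the side of C11 | O=C1C[C@@H](B4OC(C)(C)C(C)(C)O4)[C@@]2(C)[C@@H]3C(=O)C=C(C)[C@H]2[C@@H]3C1(C)C | intermediate
27 | (9R) C9 hydroxy C7 ketone | O=C1C[C@@H](O)[C@@]2(C)[C@@H]3C(=O)C=C(C)[C@H]2[C@@H]3C1(C)C | intermediate
28 | (7R,9R) C7 hydroxy C9 3-methylbutanoate, C7–OH trans to C9–O | O[C@@H]1C[C@@H](OC(=O)CC(C)C)[C@@]2(C)[C@@H]3C(=O)C=C(C)[C@H]2[C@@H]3C1(C)C | intermediate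
29 | CNP0214473.1: C7 3-methylbut-2-enoate, C9 3-methylbutanoate | CC(C)=CC(=O)O[C@@H]1C[C@@H](OC(=O)CC(C)C)[C@@]2(C)[C@@H]3C(=O)C=C(C)[C@H]2[C@@H]3C1(C)C | target

**Step count and risks**

Total step count: 17. Longest linear sequence: 16 steps (steps 1–3 and 5–17; step 4 prepares the Grignard reagent).

Steps most likely to fail:

1. Step 7. Substitution at the neopentyl-type secondary C5 may be slow, partly because C6 and the C9 arm are pressed together in the transition state. Proton transfer could then equilibrate enolate 13 to the C2 enolate and erode the regiochemistry of closure, or MeLi could metalate the mesyl methyl group. The fallback sets out from 11 and comes back at 14. The cuprate addition is worked up with aqueous NH4Cl to give the keto mesylate F1. Heating F1 with tert-butoxybis(dimethylamino)methane in toluene puts a blocking group on the less hindered C2 to give the dimethylaminomethylene ketone F2, which leaves C11 as the only α-position that can be deprotonated. KOt-Bu in t-BuOH/DMSO at 25–60 °C then closes the cyclobutane under equilibrating conditions, which can be forced without loss of regiochemistry, to give the blocked bicyclic ketone F3. Aqueous NaOH in EtOH removes the blocking group by hydrolysis and retro-Claisen loss of formate and returns 14.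

2. Step 2. The boron catalyst may turn over poorly or discriminate the aldehyde faces insufficiently with the α-quaternary aldehyde, or the syn preference may erode. The fallback sets out from 3 and 4 and comes back at 6. A fluoride-triggered aldol of the naked enolate (tris(dimethylamino)sulfonium difluorotrimethylsilicate, 5 mol %, THF, −78 °C), which is syn-selective through an extended transition state, gives the racemic syn silyl ether F4. Cold 0.5 M HCl gives the racemic syn aldol F5, and the (6S,1′S) enantiomer 6 is obtained by preparative chromatography on an amylose tris(3,5-dimethylphenylcarbamate) phase.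

3. Step 15. Borylcopper addition at C9, next to the quaternary C10, may be slow or show poor facial selectivity. The fallback sets out from 23 and comes back at 27. Kinetic deprotonation of the C8 methyl with LiHMDS (THF, −78 °C) and cold quench stops the cyclisation at the aldol stage 24 without dehydration. 27 is separated by chromatography from the C9-epimeric hydroxy ketone F6, and F6 is returned to the aldol equilibrium with catalytic KOt-Bu in THF at −20 °C and separated again.

**Further compounds**

F1 | step 7 | 3-[(dimethylphenylsilyl)methyl]-3-methyl-4-[(1S)-1-(methanesulfonyloxy)-2,2-dimethylbut-3-en-1-yl]cyclohexan-1-one, methyl trans to the C4 branch | C[Si](C)(c1ccccc1)C[C@@]2(C)CC(=O)CC[C@H]2[C@H](OS(C)(=O)=O)C(C)(C)C=C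
F2 | step 7 | C2-(dimethylaminomethylene) derivative of F1 (alkene geometry not defined) | C[Si](C)(c1ccccc1)C[C@@]2(C)CC(=O)C(=CN(C)C)C[C@H]2[C@H](OS(C)(=O)=O)C(C)(C)C=C
F3 | step 7 | C2-(dimethylaminomethylene) derivative of 14 (alkene geometry not defined) | C[Si](C)(c1ccccc1)C[C@@]2(C)[C@@H]3C(=O)C(=CN(C)C)C[C@H]2[C@@H]3C(C)(C)C=C
F4 | step 2 | racemic syn silyl ether (racemate of 5; one enantiomer drawn) | O=C2C=C(OCC)CC[C@H]2[C@H](O[Si](C)(C)C)C(C)(C)C=C
F5 | step 2 | racemic syn aldol (racemate of 6; one enantiomer drawn) | O=C2C=C(OCC)CC[C@H]2[C@H](O)C(C)(C)C=C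
F6 | step 15 | (9S) C9 hydroxy C7 ketone, C9 epimer of 27 | O=C1C[C@H](O)[C@@]2(C)[C@@H]3C(=O)C=C(C)[C@H]2[C@@H]3C1(C)C
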